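**Strategy.** The upper flavan unit is disconnected at C4–C4a and O1–C2, so ring C is grown onto ring A. Ring A is a resorcinol. Its carbon C4a lies para to the 7-oxygen and sits next to the oxygen on C8a, so the two act together as a C,O-bis-nucleophile. They fit a three-carbon unit (C4, C3, C2) that is electrophilic at both ends. One carbene-catalysed operation with a chiral triazolium salt activates a ynal carried by ring D as its unsaturated acyl azolium. Free resorcinol then forms C4–C4a and O1–C2, giving ring C as a (4R)-4-aryldihydrocoumarin. The precursor is fully benzylated (+)-gallocatechin with a propynal chain on C8. The lactone carbonyl later brings in O3 and ring B.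

Key step: step 6

**Remarks on the chemistry**
- Configuration planned for: the upper unit (rings A, C, B) is 2R,3S,4R, that is 2,3-trans-3,4-cis (4β). The lower unit (rings D, F, E) is 2R,3S. Flavan numbering of the upper unit is kept for all intermediates, open-chain ones included.
- Gallocatechin has six hydroxyl groups, so the ring-D partner and all later intermediates carry a hexa-O-benzyl unit, not a penta-O-benzyl one. A free O3 on ring F would be acylated by the acyl azolium.
- Assumption: the (5aS,10bR) antipode of the triazolium salt is taken to give 4R. If a first run shows the opposite sense, the equally available mirror-image salt is used and nothing else changes.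

**Route**

Step 1
Reactants: 1 (+)-gallocatechin
Product: 2 5,7,3',4',5'-penta-O-benzyl-(+)-gallocatechin (2R,3S; 3-OH free)
Conditions: BnBr (5.5 equiv), K2CO3, DMF, argon, 0 °C to rt
Reagents that add atoms: benzyl bromide, BrCc1ccccc1
Why: Williamson etherification in which K2CO3 alkylates only the five phenols, while exclusion of air and the halide being present from the start suppress pyrogallol oxidation and base-induced C2 epimerisation, so (2R,3S) is kept.

Step 2
Reactants: 2 5,7,3',4',5'-penta-O-benzyl-(+)-gallocatechin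
Product: 3 3,5,7,3',4',5'-hexa-O-benzyl-(+)-gallocatechin (2R,3S)
Conditions: NaH, BnBr, DMF, 0 °C to rt
Reagents that add atoms: benzyl bromide, BrCc1ccccc1
Why: Williamson etherification of the remaining secondary alcohol through its sodium alkoxide, needed because a free O3 on ring F would compete for the acyl azolium in step 6.

Step 3
Reactants: 3 hexa-O-benzyl-(+)-gallocatechin
Product: 4 8-bromo-hexa-O-benzylgallocatechin (2R,3S)
Conditions: NBS (1.0 equiv), CH2Cl2, −78 to 0 °C
Reagents that add atoms: N-bromosuccinimide, O=C1CCC(=O)N1Br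
Why: Electrophilic aromatic bromination, in which ring D is the only ring activated by three oxygen donors and benzylated catechin-type flavans are known to take one equivalent of NBS at C8 rather than C6.

Step 4
Reactants: 4 8-bromo-hexa-O-benzylgallocatechin; 5 propargyl alcohol
Product: 6 3-(hexa-O-benzylgallocatechin-8-yl)prop-2-yn-1-ol
Conditions: 5 (1.5 equiv), Pd(PhCN)2Cl2 (5 mol %), P(t-Bu)3·HBF4 (10 mol %), CuI (5 mol %), i-Pr2NH, 1,4-dioxane, rt to 50 °C
Reagents that add atoms: none
Why: Sonogashira coupling, in which the bulky electron-rich phosphine lets zerovalent palladium insert into this electron-rich, doubly ortho-substituted aryl bromide, and propargyl alcohol delivers C4, C3 and C2 of the upper unit in one piece.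

Step 5
Reactants: 6 3-(hexa-O-benzylgallocatechin-8-yl)prop-2-yn-1-ol
Product: 7 3-(hexa-O-benzylgallocatechin-8-yl)prop-2-ynal
Conditions: activated MnO2 (excess), CH2Cl2, rt
Reagents that add atoms: none
Why: Selective MnO2 oxidation of a propargylic alcohol to the ynal under neutral conditions, which leaves the benzyl ethers and both stereocentres of ring F untouched.

Step 6
Reactants: 7 3-(hexa-O-benzylgallocatechin-8-yl)prop-2-ynal; 8 resorcinol
Product: 10 (4R)-7-hydroxy-4-(hexa-O-benzylgallocatechin-8-yl)chroman-2-one, via unsaturated acyl azolium 9 (not isolated)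
Conditions: 8 (3 equiv), (5aS,10bR)-2-mesityl-5a,10b-dihydro-4H,6H-indeno[2,1-b][1,2,4]triazolo[4,3-d][1,4]oxazin-2-ium tetrafluoroborate (20 mol %), i-Pr2NEt (30 mol %), 4 Å molecular sieves, toluene/THF 3:1, 40 °C
Reagents that add atoms: none
Why: Proposed new method: the carbene adds to the formyl group of 7 and proton transfer through the allenol (internal redox) gives the (E)-unsaturated acyl azolium 9; resorcinol monoanion then joins the ring carbon that is ortho to one oxygen and para to the other to the beta-carbon (C4–C4a), either by direct conjugate addition or by 1,2-addition and [3,3] shift, and after rearomatisation and protonation at C3 the neighbouring oxygen attacks the acyl carbon (O1–C2) and expels the carbene. The closest known reaction type is the carbene-catalysed [3+3] annulation of ynals, enals or 2-bromoenals with naphthols, kojic acids and electron-rich phenols to 4-substituted dihydrocoumarins and dihydropyranones; neither resorcinol itself nor a beta-aryl group flanked by two ortho oxygens has been shown. Ring C closes by 6-exo-trig lactonisation after the intermolecular C–C bond has formed. C4, the only new stereocentre, is fixed by the aminoindanol backbone and N-mesityl group of the triazolium, which leave one face of the planar acyl azolium open, so the distant centres of ring F should cause no more than a mild match or mismatch. The step needs C- over O-attack and the right ring carbon: aryl ester formation is reversible under carbene catalysis and drains into the lactone, the two productive carbons of resorcinol are equivalent by symmetry and each has a hydroxyl next to it, and the carbon between the two hydroxyls is too crowded for this bulky acceptor. Excess resorcinol keeps the less nucleophilic product phenol from reacting a second time, and the benzyl group on O3 of ring F removes the only competing alcohol.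

Step 7
Reactants: 10 (4R)-7-hydroxy-4-(hexa-O-benzylgallocatechin-8-yl)chroman-2-one
Product: 11 (4R)-7-benzyloxy-4-(hexa-O-benzylgallocatechin-8-yl)chroman-2-one
Conditions: BnBr, K2CO3, dry acetone, rt
Reagents that add atoms: benzyl bromide, BrCc1ccccc1
Why: Williamson etherification of the single phenol under anhydrous, mildly basic conditions that an aryl lactone tolerates, which removes the acidic 7-OH before the enolate chemistry.

Step 8
Reactants: 11 (4R)-7-benzyloxy-4-(hexa-O-benzylgallocatechin-8-yl)chroman-2-one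
Product: 13 (3R,4R)-7-benzyloxy-3-hydroxy-4-(hexa-O-benzylgallocatechin-8-yl)chroman-2-one (3,4-trans), via potassium enolate 12 (not isolated)
Conditions: KN(SiMe3)2, THF, −78 °C; 2-(phenylsulfonyl)-3-phenyloxaziridine, −78 °C; AcOH
Reagents that add atoms: 2-(phenylsulfonyl)-3-phenyloxaziridine, O=S(=O)(N1OC1c1ccccc1)c1ccccc1
Why: Davis enolate oxidation, in which the bulky ring-D aryl group sits pseudoaxial on C4 of the flattened lactone enolate, so oxygen is transferred to the opposite face and the 3,4-trans alcohol (3R) results.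

Step 9
Reactants: 13 (3R,4R)-7-benzyloxy-3-hydroxy-4-(hexa-O-benzylgallocatechin-8-yl)chroman-2-one
Product: 14 (3R,4R)-3,7-bis(benzyloxy)-4-(hexa-O-benzylgallocatechin-8-yl)chroman-2-one (3,4-trans)
Conditions: BnBr, Ag2O, 4 Å molecular sieves, CH2Cl2, rt, dark
Reagents that add atoms: benzyl bromide, BrCc1ccccc1
Why: Ag2O-promoted benzylation, the mild Williamson variant routinely used for alpha-hydroxy esters, caps O3 without opening the aryl lactone.

Step 10
Reactants: 14 (3R,4R)-3,7-bis(benzyloxy)-4-(hexa-O-benzylgallocatechin-8-yl)chroman-2-one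
Product: 16 (3S,4R)-3,7-bis(benzyloxy)-4-(hexa-O-benzylgallocatechin-8-yl)chroman-2-one (3,4-cis), via potassium enolate 15 (not isolated)
Conditions: KN(SiMe3)2, THF, −78 to −40 °C; t-BuCO2H (excess) in THF, −78 °C
Reagents that add atoms: none
Why: Deprotonation and kinetic protonation (contra-thermodynamic epimerisation of a lactone), in which C3 becomes planar and the same pseudoaxial C4 aryl group forces the proton to arrive anti to it, so O3 ends up cis to the aryl group (3S) without any leaving group on C3 next to the migration-prone trialkoxyaryl ring.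

Step 11
Reactants: 16 (3S,4R)-3,7-bis(benzyloxy)-4-(hexa-O-benzylgallocatechin-8-yl)chroman-2-one
Product: 17 (3S,4R)-3,7-bis(benzyloxy)-4-(hexa-O-benzylgallocatechin-8-yl)chroman-2-ol (lactol, mixture at C2)
Conditions: i-Bu2AlH (1.1 equiv), toluene, −78 °C; aq. potassium sodium tartrate (KNaC4H4O6)
Reagents that add atoms: none
Why: Partial reduction of a lactone with i-Bu2AlH, well established for 4-aryldihydrocoumarins, stops at the lactol at −78 °C and is not basic enough to disturb C3.

Step 12
Reactants: 17 lactol; 18 5-bromo-1,2,3-tris(benzyloxy)benzene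
Product: 20 (1S,2S,3R)-2-benzyloxy-3-(4-benzyloxy-2-hydroxyphenyl)-3-(hexa-O-benzylgallocatechin-8-yl)-1-[3,4,5-tris(benzyloxy)phenyl]propan-1-ol (2S,3S,4R in flavan numbering), via arylmagnesium bromide 19 (not isolated)
Conditions: 18, Mg, cat. I2, THF, 50 °C; then 17 (3 equiv of 19), THF/CH2Cl2, −78 to 0 °C; H2O
Reagents that add atoms: none
Why: Grignard addition to a lactol, in which the first equivalent opens it to the magnesium phenoxide aldehyde and aryl transfer within the Cram chelate (Mg bound to the aldehyde oxygen and O3) occurs opposite to the bulky C4 diarylmethyl group, giving the 2,3-syn alcohol.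

Step 13
Reactants: 20 open-chain phenol alcohol
Product: 21 undeca-O-benzyl-robinetinidol-(4β→8)-gallocatechin (upper unit 2R,3S,4R; lower unit 2R,3S)
Conditions: PPh3, DIAD, THF, 0 °C to rt
Reagents that add atoms: none
Why: Intramolecular Mitsunobu etherification (6-exo-tet), in which the only free alcohol is activated and displaced by the ring-A phenoxide with inversion (2S to 2R), and should the electron-rich benzylic centre ionise instead, the ion pair should close to the same 2,3-trans isomer with ring B and O3 equatorial.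

Step 14
Reactants: 21 undeca-O-benzyl-robinetinidol-(4β→8)-gallocatechin
Product: 22 robinetinidol-(4β→8)-gallocatechin (CNP0275321.1)
Conditions: H2 (1 atm), Pd(OH)2/C, THF/MeOH, rt, argon during work-up
Reagents that add atoms: none
Why: Global hydrogenolysis of eleven benzyl ethers over Pd(OH)2/C, the usual last step for proanthocyanidins, leaves both C2–O1 bonds, the C4–C8 bond and all five stereocentres intact.

**Compound list**

1 | (+)-gallocatechin (2R,3S) | Oc1cc(O)c2c(c1)O[C@H](c1cc(O)c(O)c(O)c1)[C@@H](O)C2 | starting material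
2 | 5,7,3',4',5'-penta-O-benzyl-(+)-gallocatechin | c1c(OCc3ccccc3)cc(OCc3ccccc3)c2c1O[C@H](c1cc(OCc3ccccc3)c(OCc3ccccc3)c(OCc3ccccc3)c1)[C@@H](O)C2 | intermediate
3 | 3,5,7,3',4',5'-hexa-O-benzyl-(+)-gallocatechin | c1c(OCc3ccccc3)cc(OCc3ccccc3)c2c1O[C@H](c1cc(OCc3ccccc3)c(OCc3ccccc3)c(OCc3ccccc3)c1)[C@@H](OCc3ccccc3)C2 | intermediate
4 | 8-bromo-hexa-O-benzylgallocatechin | Brc1c(OCc3ccccc3)cc(OCc3ccccc3)c2c1O[C@H](c1cc(OCc3ccccc3)c(OCc3ccccc3)c(OCc3ccccc3)c1)[C@@H](OCc3ccccc3)C2 | intermediate
5 | propargyl alcohol | C#CCO | starting material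
6 | 3-(hexa-O-benzylgallocatechin-8-yl)prop-2-yn-1-ol | OCC#Cc1c(OCc3ccccc3)cc(OCc3ccccc3)c2c1O[C@H](c1cc(OCc3ccccc3)c(OCc3ccccc3)c(OCc3ccccc3)c1)[C@@H](OCc3ccccc3)C2 | intermediate
7 | 3-(hexa-O-benzylgallocatechin-8-yl)prop-2-ynal | O=CC#Cc1c(OCc3ccccc3)cc(OCc3ccccc3)c2c1O[C@H](c1cc(OCc3ccccc3)c(OCc3ccccc3)c(OCc3ccccc3)c1)[C@@H](OCc3ccccc3)C2 | intermediate
8 | resorcinol | Oc1cccc(O)c1 | starting material
9 | (E)-3-(hexa-O-benzylgallocatechin-8-yl)acryloyl group on the carbene carbon of the (5aS,10bR)-2-mesityl-indeno-triazolo-oxazinium ring, tetrafluoroborate | Cc1cc(C)c(c(C)c1)[n+]1nc2CO[C@H]3Cc4ccccc4[C@H]3n2c1C(=O)/C=C/c1c(OCc3ccccc3)cc(OCc3ccccc3)c2c1O[C@H](c1cc(OCc3ccccc3)c(OCc3ccccc3)c(OCc3ccccc3)c1)[C@@H](OCc3ccccc3)C2.F[B-](F)(F)F | intermediate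
10 | (4R)-7-hydroxy-4-(hexa-O-benzylgallocatechin-8-yl)chroman-2-one | Oc1ccc2c(c1)OC(=O)C[C@H]2c1c(OCc3ccccc3)cc(OCc3ccccc3)c2c1O[C@H](c1cc(OCc3ccccc3)c(OCc3ccccc3)c(OCc3ccccc3)c1)[C@@H](OCc3ccccc3)C2 | intermediate
11 | (4R)-7-benzyloxy-4-(hexa-O-benzylgallocatechin-8-yl)chroman-2-one | O(Cc3ccccc3)c1ccc2c(c1)OC(=O)C[C@H]2c1c(OCc3ccccc3)cc(OCc3ccccc3)c2c1O[C@H](c1cc(OCc3ccccc3)c(OCc3ccccc3)c(OCc3ccccc3)c1)[C@@H](OCc3ccccc3)C2 | intermediate
12 | potassium enolate of 11 | [K+].O(Cc3ccccc3)c1ccc2c(c1)OC([O-])=C[C@H]2c1c(OCc3ccccc3)cc(OCc3ccccc3)c2c1O[C@H](c1cc(OCc3ccccc3)c(OCc3ccccc3)c(OCc3ccccc3)c1)[C@@H](OCc3ccccc3)C2 | intermediate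
13 | (3R,4R)-7-benzyloxy-3-hydroxy-4-(hexa-O-benzylgallocatechin-8-yl)chroman-2-one (3,4-trans) | O(Cc3ccccc3)c1ccc2c(c1)OC(=O)[C@H](O)[C@H]2c1c(OCc3ccccc3)cc(OCc3ccccc3)c2c1O[C@H](c1cc(OCc3ccccc3)c(OCc3ccccc3)c(OCc3ccccc3)c1)[C@@H](OCc3ccccc3)C2 | intermediate
14 | (3R,4R)-3,7-bis(benzyloxy)-4-(hexa-O-benzylgallocatechin-8-yl)chroman-2-one (3,4-trans) | O(Cc3ccccc3)c1ccc2c(c1)OC(=O)[C@H](OCc3ccccc3)[C@H]2c1c(OCc3ccccc3)cc(OCc3ccccc3)c2c1O[C@H](c1cc(OCc3ccccc3)c(OCc3ccccc3)c(OCc3ccccc3)c1)[C@@H](OCc3ccccc3)C2 | intermediate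
15 | potassium enolate of 14 | [K+].O(Cc3ccccc3)c1ccc2c(c1)OC([O-])=C(OCc3ccccc3)[C@H]2c1c(OCc3ccccc3)cc(OCc3ccccc3)c2c1O[C@H](c1cc(OCc3ccccc3)c(OCc3ccccc3)c(OCc3ccccc3)c1)[C@@H](OCc3ccccc3)C2 | intermediate
16 | (3S,4R)-3,7-bis(benzyloxy)-4-(hexa-O-benzylgallocatechin-8-yl)chroman-2-one (3,4-cis) | O(Cc3ccccc3)c1ccc2c(c1)OC(=O)[C@@H](OCc3ccccc3)[C@H]2c1c(OCc3ccccc3)cc(OCc3ccccc3)c2c1O[C@H](c1cc(OCc3ccccc3)c(OCc3ccccc3)c(OCc3ccccc3)c1)[C@@H](OCc3ccccc3)C2 | intermediate
17 | (3S,4R)-3,7-bis(benzyloxy)-4-(hexa-O-benzylgallocatechin-8-yl)chroman-2-ol (C2 mixture) | O(Cc3ccccc3)c1ccc2c(c1)OC(O)[C@@H](OCc3ccccc3)[C@H]2c1c(OCc3ccccc3)cc(OCc3ccccc3)c2c1O[C@H](c1cc(OCc3ccccc3)c(OCc3ccccc3)c(OCc3ccccc3)c1)[C@@H](OCc3ccccc3)C2 | intermediate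
18 | 5-bromo-1,2,3-tris(benzyloxy)benzene | Brc1cc(OCc2ccccc2)c(OCc2ccccc2)c(OCc2ccccc2)c1 | starting material
19 | 3,4,5-tris(benzyloxy)phenylmagnesium bromide | Br[Mg]c1cc(OCc2ccccc2)c(OCc2ccccc2)c(OCc2ccccc2)c1 | intermediate
20 | (1S,2S,3R)-2-benzyloxy-3-(4-benzyloxy-2-hydroxyphenyl)-3-(hexa-O-benzylgallocatechin-8-yl)-1-[3,4,5-tris(benzyloxy)phenyl]propan-1-ol | O[C@@H](c1cc(OCc3ccccc3)c(OCc3ccccc3)c(OCc3ccccc3)c1)[C@@H](OCc3ccccc3)[C@H](c1ccc(OCc3ccccc3)cc1O)c1c(OCc3ccccc3)cc(OCc3ccccc3)c2c1O[C@H](c1cc(OCc3ccccc3)c(OCc3ccccc3)c(OCc3ccccc3)c1)[C@@H](OCc3ccccc3)C2 | intermediate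
21 | undeca-O-benzyl-robinetinidol-(4β→8)-gallocatechin | O(Cc3ccccc3)c1ccc2c(c1)O[C@H](c1cc(OCc3ccccc3)c(OCc3ccccc3)c(OCc3ccccc3)c1)[C@@H](OCc3ccccc3)[C@H]2c1c(OCc3ccccc3)cc(OCc3ccccc3)c2c1O[C@H](c1cc(OCc3ccccc3)c(OCc3ccccc3)c(OCc3ccccc3)c1)[C@@H](OCc3ccccc3)C2 | intermediate
22 | robinetinidol-(4β→8)-gallocatechin, CNP0275321.1 | Oc1ccc2c(c1)O[C@H](c1cc(O)c(O)c(O)c1)[C@@H](O)[C@H]2c1c(O)cc(O)c2c1O[C@H](c1cc(O)c(O)c(O)c1)[C@@H](O)C2 | target

**Step count**
- Total steps: 14.
- Longest linear sequence: 14, from (+)-gallocatechin.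

**Steps most likely to fail**

1. **Step 6 (the labelled step).**
   - Risk: the beta-carbon of the acyl azolium is deactivated by the trialkoxyaryl donor and screened by two ortho oxygens. Conjugate addition may therefore be too slow, the ynal may drain into simple ester formation, or facial selectivity may be poor.
   - Fallback with known chemistry, from 4 back to 10: bromine–lithium exchange on 4 (n-BuLi, THF, −78 °C) and formylation with DMF would give hexa-O-benzylgallocatechin-8-carbaldehyde F1. Knoevenagel condensation with Meldrum's acid (cat. piperidinium acetate, toluene, rt) would give the arylidene Meldrum's acid F2. Yb(OTf)3-catalysed Friedel–Crafts conjugate addition of resorcinol 8, followed by lactonisation with loss of acetone and CO2 (MeCN, 60 °C), would form the same two bonds. This would give 10 beside its (4S)-epimer F3.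
   - Consequence: C4 is not controlled in this variant. The two products are diastereomers because of ring F, so they would be separated by chromatography.

2. **Step 10.**
   - Risk: enolisation of the shielded C3–H may be slow or incomplete, the proton may not discriminate well enough between the two faces, or the product may re-equilibrate on warming.
   - Fallback, from 13 back to 16: Mitsunobu inversion of 13 with chloroacetic acid (PPh3, DIAD, toluene, 0 °C to rt) would give the 3,4-cis chloroacetate F4. Thiourea (THF/EtOH, 40 °C) would remove the chloroacetyl group without opening the aryl lactone and give the (3S,4R)-3-hydroxy lactone F5. BnBr/Ag2O as in step 9 would then give 16.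
   - Consequence: C–O inversion replaces C–H re-formation. Its own hazard is participation of the ring-D aryl group once C3 carries a leaving group, which is why it is only the second choice.

3. **Step 13.**
   - Risk: ionisation at C2 could erode the stereochemical fidelity of the closure, and elimination towards the C2–C3 enol ether could compete.
   - Fallback, from 17 back to 21 (it also bypasses step 12): ring C stays closed and ring B enters as the nucleophile. PhSO2H and CaCl2 in CH2Cl2 would convert lactol 17 into the (3S,4R)-2-(phenylsulfonyl)chroman F6. Reagent 19 and ZnBr2 in THF would give 3,4,5-tris(benzyloxy)phenylzinc bromide F7. F6 and F7 (THF, 0 °C to rt) would react through the ring-C oxocarbenium ion, which is the known substitution of anomeric sulfones by organozinc reagents.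
   - Consequence: the aryl group would enter C2 from the face opposite to both O3 and the C4 aryl group. That is the 2,3-trans-2,4-trans arrangement of 21.

Further compounds
F1 | step 6 | hexa-O-benzylgallocatechin-8-carbaldehyde | O=Cc1c(OCc3ccccc3)cc(OCc3ccccc3)c2c1O[C@H](c1cc(OCc3ccccc3)c(OCc3ccccc3)c(OCc3ccccc3)c1)[C@@H](OCc3ccccc3)C2
F2 | step 6 | 5-[(hexa-O-benzylgallocatechin-8-yl)methylidene]-2,2-dimethyl-1,3-dioxane-4,6-dione | CC1(C)OC(=O)C(C(=O)O1)=Cc1c(OCc3ccccc3)cc(OCc3ccccc3)c2c1O[C@H](c1cc(OCc3ccccc3)c(OCc3ccccc3)c(OCc3ccccc3)c1)[C@@H](OCc3ccccc3)C2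
F3 | step 6 | (4S)-7-hydroxy-4-(hexa-O-benzylgallocatechin-8-yl)chroman-2-one | Oc1ccc2c(c1)OC(=O)C[C@@H]2c1c(OCc3ccccc3)cc(OCc3ccccc3)c2c1O[C@H](c1cc(OCc3ccccc3)c(OCc3ccccc3)c(OCc3ccccc3)c1)[C@@H](OCc3ccccc3)C2
F4 | step 10 | (3S,4R)-7-benzyloxy-3-(chloroacetoxy)-4-(hexa-O-benzylgallocatechin-8-yl)chroman-2-one | O(Cc3ccccc3)c1ccc2c(c1)OC(=O)[C@@H](OC(=O)CCl)[C@H]2c1c(OCc3ccccc3)cc(OCc3ccccc3)c2c1O[C@H](c1cc(OCc3ccccc3)c(OCc3ccccc3)c(OCc3ccccc3)c1)[C@@H](OCc3ccccc3)C2
F5 | step 10 | (3S,4R)-7-benzyloxy-3-hydroxy-4-(hexa-O-benzylgallocatechin-8-yl)chroman-2-one | O(Cc3ccccc3)c1ccc2c(c1)OC(=O)[C@@H](O)[C@H]2c1c(OCc3ccccc3)cc(OCc3ccccc3)c2c1O[C@H](c1cc(OCc3ccccc3)c(OCc3ccccc3)c(OCc3ccccc3)c1)[C@@H](OCc3ccccc3)C2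
F6 | step 13 | (3S,4R)-3,7-bis(benzyloxy)-4-(hexa-O-benzylgallocatechin-8-yl)-2-(phenylsulfonyl)chroman (C2 mixture) | O(Cc3ccccc3)c1ccc2c(c1)OC(S(=O)(=O)c1ccccc1)[C@@H](OCc3ccccc3)[C@H]2c1c(OCc3ccccc3)cc(OCc3ccccc3)c2c1O[C@H](c1cc(OCc3ccccc3)c(OCc3ccccc3)c(OCc3ccccc3)c1)[C@@H](OCc3ccccc3)C2
F7 | step 13 | 3,4,5-tris(benzyloxy)phenylzinc bromide | Br[Zn]c1cc(OCc2ccccc2)c(OCc2ccccc2)c(OCc2ccccc2)c1
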